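**Plan**

- Numbering: ring O1, C2 (lactone C=O), C3, C4, C5; chain C6 to C18 (C18 is the ketone carbon). The retrosynthesis cuts C3–C4 (Dieckmann) and C5=C6 (olefination) of the tetronic acid, then C16–C17, C14–C15, C12–C13 together with C11–CH3, and last C8–C9.
- Enabling feature: C18(=O)–C17H2–C16H2–C15(CH3)=C14H is a γ,δ-unsaturated ketone with an E-trisubstituted alkene. This is the retron of a Claisen rearrangement of a C14 isopropenyl carbinol through its 1-(furan-3-yl)vinyl ether.
- Forward: hydroxy ester 1 gives the C6–C12 alkyne (C8–C9 by copper-catalysed coupling). Methylalumination and ethylene oxide add C11–CH3 and C12–C13, oxidation and isopropenyl Grignard addition add C14–C15, and the ketal Claisen rearrangement adds C16–C17.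
- The C6 aldehyde is then olefinated to a 2-acyloxy-enoate (C5=C6), and Dieckmann closure makes the only ring formed in the route; the furan is bought.
- Stereochemistry: C7 (S) comes from methyl (R)-3-hydroxy-2-methylpropanoate. E-C11=C12 comes from syn-carbometalation, E-C14=C15 from the chair transition state of the rearrangement, and E-C5=C6 from a kinetically controlled olefination with a bis(trifluoroethyl) phosphonate.

Key step: step 10

Remark: the SMILES places C7 on the same side of C5=C6 as C4 (5E), the less stable geometry of a 5-ylidene tetronic acid, so this bond is set kinetically and not equilibrated afterwards.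

**Step 1**
Reactants: 1 methyl (R)-3-hydroxy-2-methylpropanoate
Product: 2 methyl (R)-3-[(tert-butyldimethylsilyl)oxy]-2-methylpropanoate
Conditions: TBSCl, imidazole, CH2Cl2, 0 °C → rt
Reagents that add atoms: tert-butyldimethylsilyl chloride, CC(C)(C)[Si](C)(C)Cl
Why: Imidazole-mediated silylation of a primary alcohol is mild enough not to epimerise the α-methyl ester.

**Step 2**
Reactants: 2 methyl (R)-3-[(tert-butyldimethylsilyl)oxy]-2-methylpropanoate
Product: 3 (S)-3-[(tert-butyldimethylsilyl)oxy]-2-methylpropan-1-ol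
Conditions: i-Bu2AlH (2.2 equiv), CH2Cl2, −78 °C → 0 °C
Reagents that add atoms: none
Why: Hydride reduction of the ester to the primary alcohol leaves the silyl ether and the stereocentre untouched; the descriptor changes only because the priorities change.

**Step 3**
Reactants: 3 (S)-3-[(tert-butyldimethylsilyl)oxy]-2-methylpropan-1-ol
Product: 4 (R)-tert-butyl(3-iodo-2-methylpropoxy)dimethylsilane
Conditions: PPh3, I2, imidazole, CH2Cl2, 0 °C → rt
Reagents that add atoms: iodine, II
Why: Appel-type iodination proceeds by SN2 displacement at the primary carbon, so the neighbouring stereocentre is not involved.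

**Step 4**
Reactants: 4 (R)-tert-butyl(3-iodo-2-methylpropoxy)dimethylsilane; 5 (4-bromobut-1-yn-1-yl)trimethylsilane
Product: 7 (S)-tert-butyldimethyl{[2-methyl-7-(trimethylsilyl)hept-6-yn-1-yl]oxy}silane, via butynyl Grignard reagent 6 (not isolated)
Conditions: 5, Mg, THF, rt → 40 °C; then 4, Li2CuCl4 (5 mol %), THF, −20 °C → rt
Reagents that add atoms: none
Why: Copper-catalysed (Kochi-type) coupling of a primary alkyl iodide with a primary alkyl Grignard reagent forms C8–C9; the C-silyl cap keeps the alkyne from protonating the Grignard reagent.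

**Step 5**
Reactants: 7 (S)-tert-butyldimethyl{[2-methyl-7-(trimethylsilyl)hept-6-yn-1-yl]oxy}silane
Product: 8 (S)-tert-butyldimethyl[(2-methylhept-6-yn-1-yl)oxy]silane
Conditions: K2CO3 (0.2 equiv), MeOH, rt
Reagents that add atoms: none
Why: Methoxide-mediated protodesilylation cleaves the alkynyl C–Si bond selectively, while the primary silyl ether is stable to these conditions.

**Step 6**
Reactants: 8 (S)-tert-butyldimethyl[(2-methylhept-6-yn-1-yl)oxy]silane; 9 ethylene oxide
Product: 12 (3E,8S)-9-[(tert-butyldimethylsilyl)oxy]-4,8-dimethylnon-3-en-1-ol, via alkenyldimethylalane 10 (not isolated), via lithium alkenylalanate 11 (not isolated)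
Conditions: AlMe3 (2.5 equiv), Cp2ZrCl2 (0.25 equiv), CH2Cl2, 0 °C → rt; volatiles removed, THF/hexane, n-BuLi, −78 °C; then 9 (excess), −78 °C → rt
Reagents that add atoms: trimethylaluminium, C[Al](C)C
Why: Zirconium-catalysed methylalumination (Negishi carboalumination) adds methyl and aluminium syn with methyl on the internal carbon, and the alanate transfers its alkenyl group to ethylene oxide with retention, which sets E-C11=C12.

**Step 7**
Reactants: 12 (3E,8S)-9-[(tert-butyldimethylsilyl)oxy]-4,8-dimethylnon-3-en-1-ol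
Product: 13 (3E,8S)-9-[(tert-butyldimethylsilyl)oxy]-4,8-dimethylnon-3-enal
Conditions: Dess–Martin periodinane, NaHCO3, CH2Cl2, 0 °C → rt; used at once
Reagents that add atoms: none
Why: Buffered Dess–Martin oxidation is neutral and should give the β,γ-unsaturated aldehyde without moving the double bond into conjugation.

**Step 8**
Reactants: 13 (3E,8S)-9-[(tert-butyldimethylsilyl)oxy]-4,8-dimethylnon-3-enal; 14 isopropenylmagnesium bromide
Product: 15 (5E,10S)-11-[(tert-butyldimethylsilyl)oxy]-2,6,10-trimethylundeca-1,5-dien-3-ol (both C3 epimers)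
Conditions: THF, −78 °C
Reagents that add atoms: none
Why: Grignard 1,2-addition at low temperature outruns enolisation of the aldehyde; the new carbinol centre (C14 of the target) need not be controlled because step 10 destroys it.

**Step 9**
Reactants: 16 3-acetylfuran
Product: 17 3-(1,1-dimethoxyethyl)furan
Conditions: HC(OMe)3, MeOH, TsOH (1 mol %), rt; Et3N quench, distillation
Reagents that add atoms: methanol, CO; trimethyl orthoformate, COC(OC)OC
Why: Acid-catalysed ketalisation is driven by the orthoformate as water scavenger, and the electron-poor 3-acylfuran tolerates the catalytic acid.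

**Step 10**
Reactants: 15 (5E,10S)-11-[(tert-butyldimethylsilyl)oxy]-2,6,10-trimethylundeca-1,5-dien-3-ol; 17 3-(1,1-dimethoxyethyl)furan
Product: 20 (4E,7E,12S)-13-[(tert-butyldimethylsilyl)oxy]-1-(furan-3-yl)-4,8,12-trimethyltrideca-4,7-dien-1-one, via mixed ketal 18 (not isolated), via allyl vinyl ether 19 (not isolated)
Conditions: 17 (4 equiv), EtCO2H (10 mol %), xylene, 135 °C, MeOH distilled off
Reagents that add atoms: none
Why: Propanoic acid catalyses exchange of one methoxy group of 17 for the C14 hydroxyl (mixed ketal 18), loss of methanol gives the allyl 1-(furan-3-yl)vinyl ether 19, and this undergoes a thermal [3,3]-sigmatropic shift through a chair transition state that forms the C16–C17 bond, the C14=C15 alkene and the C18 ketone in one event. The closest known reaction type is the ketal Claisen rearrangement of 2-methylalk-1-en-3-ols with ketone dimethyl ketals, which gives E γ,δ-unsaturated ketones. No ring is closed and no stereocentre is created; the C14 carbinol centre is consumed, so both epimers of 15 converge. The selectivity needed is E at C14=C15, and it is secured by the C13 chain taking the pseudo-equatorial position of the chair, where it avoids a 1,3-diaxial clash with the substituents on C18. The enol ether can form only toward the methyl group of the ketal, so there is no regiochemical choice, and the weak acid should spare the furan, the silyl ether, C7 and the C11=C12 alkene.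

**Step 11**
Reactants: 20 (4E,7E,12S)-13-[(tert-butyldimethylsilyl)oxy]-1-(furan-3-yl)-4,8,12-trimethyltrideca-4,7-dien-1-one
Product: 21 (4E,7E,12S)-1-(furan-3-yl)-13-hydroxy-4,8,12-trimethyltrideca-4,7-dien-1-one
Conditions: Bu4NF (1.2 equiv), THF, 0 °C → rt
Reagents that add atoms: none
Why: Fluoride-mediated desilylation frees the primary alcohol and should not affect the ketone, the furan or the skipped diene.

**Step 12**
Reactants: 21 (4E,7E,12S)-1-(furan-3-yl)-13-hydroxy-4,8,12-trimethyltrideca-4,7-dien-1-one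
Product: 22 (2S,6E,9E)-13-(furan-3-yl)-2,6,10-trimethyl-13-oxotrideca-6,9-dienal
Conditions: Dess–Martin periodinane, NaHCO3, CH2Cl2, 0 °C → rt; used crude
Reagents that add atoms: none
Why: Buffered Dess–Martin oxidation is non-basic and should give the α-methyl aldehyde without epimerising C7 (C2 of 22).

**Step 13**
Reactants: 23 methyl 2-[bis(2,2,2-trifluoroethoxy)phosphoryl]acetate
Product: 24 methyl 2-[bis(2,2,2-trifluoroethoxy)phosphoryl]-2-diazoacetate
Conditions: 4-acetamidobenzenesulfonyl azide, DBU, MeCN, 0 °C → rt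
Reagents that add atoms: 4-acetamidobenzenesulfonyl azide, CC(=O)Nc1ccc(cc1)S(=O)(=O)N=[N+]=[N-]
Why: Regitz diazo transfer to the acidic methylene of a phosphonoacetate is standard, and the electron-poor phosphonate makes deprotonation easier.

**Step 14**
Reactants: 24 methyl 2-[bis(2,2,2-trifluoroethoxy)phosphoryl]-2-diazoacetate
Product: 25 methyl 2-[bis(2,2,2-trifluoroethoxy)phosphoryl]-2-(propanoyloxy)acetate (racemic)
Conditions: Rh2(OAc)4 (1 mol %), EtCO2H (3 equiv), ClCH2CH2Cl, 70 °C
Reagents that add atoms: propanoic acid, CCC(=O)O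
Why: Rhodium-carbenoid O–H insertion of a diazophosphonoacetate into a carboxylic acid installs the acyloxy group directly at the carbon that bears the phosphonate.

**Step 15**
Reactants: 22 (2S,6E,9E)-13-(furan-3-yl)-2,6,10-trimethyl-13-oxotrideca-6,9-dienal; 25 methyl 2-[bis(2,2,2-trifluoroethoxy)phosphoryl]-2-(propanoyloxy)acetate
Product: 26 methyl (2E,4S,8E,11E)-15-(furan-3-yl)-4,8,12-trimethyl-15-oxo-2-(propanoyloxy)pentadeca-2,8,11-trienoate
Conditions: 25 (1.3 equiv), KN(SiMe3)2 (1.25 equiv), 18-crown-6, THF, −78 °C; then 22, −78 °C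
Reagents that add atoms: none
Why: In this Still–Gennari-type Horner–Wadsworth–Emmons olefination the electron-poor phosphonate should make elimination from the kinetic adduct faster than its reversal, placing the C4 chain cis to the ester (2E) as with the α-alkyl and α-bromo reagents of this type; the aldehyde reacts ahead of the furyl ketone and the weakly basic phosphonate anion should not epimerise the α-centre.

**Step 16**
Reactants: 26 methyl (2E,4S,8E,11E)-15-(furan-3-yl)-4,8,12-trimethyl-15-oxo-2-(propanoyloxy)pentadeca-2,8,11-trienoate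
Product: 27 (5E)-5-[(2S,6E,9E)-13-(furan-3-yl)-2,6,10-trimethyl-13-oxotrideca-6,9-dien-1-ylidene]-4-hydroxy-3-methylfuran-2(5H)-one
Conditions: LiN(SiMe3)2 (3.2 equiv), THF, −78 °C → −20 °C (26 added slowly to the base); then cold 0.5 M HCl to pH 3
Reagents that add atoms: none
Why: In this Dieckmann (intramolecular Claisen) condensation of an α-acyloxy ester, one equivalent of base holds the furyl ketone as its enolate and a second forms the propanoate enolate, which closes 5-exo-trig onto the methyl ester; the enoate geometry is carried into C5=C6 and the product is protected as its tetronate anion until the acidic work-up.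

**Compound list**

1 | methyl (R)-3-hydroxy-2-methylpropanoate | OC[C@@H](C)C(=O)OC | starting material
2 | methyl (R)-3-[(tert-butyldimethylsilyl)oxy]-2-methylpropanoate | CC(C)(C)[Si](C)(C)OC[C@@H](C)C(=O)OC | intermediate
3 | (S)-3-[(tert-butyldimethylsilyl)oxy]-2-methylpropan-1-ol | CC(C)(C)[Si](C)(C)OC[C@@H](C)CO | intermediate
4 | (R)-tert-butyl(3-iodo-2-methylpropoxy)dimethylsilane | CC(C)(C)[Si](C)(C)OC[C@@H](C)CI | intermediate
5 | (4-bromobut-1-yn-1-yl)trimethylsilane | C[Si](C)(C)C#CCCBr | starting material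
6 | [4-(trimethylsilyl)but-3-yn-1-yl]magnesium bromide | C[Si](C)(C)C#CCC[Mg]Br | intermediate
7 | (S)-tert-butyldimethyl{[2-methyl-7-(trimethylsilyl)hept-6-yn-1-yl]oxy}silane | CC(C)(C)[Si](C)(C)OC[C@@H](C)CCCC#C[Si](C)(C)C | intermediate
8 | (S)-tert-butyldimethyl[(2-methylhept-6-yn-1-yl)oxy]silane | CC(C)(C)[Si](C)(C)OC[C@@H](C)CCCC#C | intermediate
9 | ethylene oxide | C1CO1 | starting material
10 | {(1E,6S)-7-[(tert-butyldimethylsilyl)oxy]-2,6-dimethylhept-1-en-1-yl}dimethylalane | CC(C)(C)[Si](C)(C)OC[C@@H](C)CCC/C(C)=C/[Al](C)C | intermediate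
11 | lithium butyl{(1E,6S)-7-[(tert-butyldimethylsilyl)oxy]-2,6-dimethylhept-1-en-1-yl}dimethylalanate | CC(C)(C)[Si](C)(C)OC[C@@H](C)CCC/C(C)=C/[Al-](C)(C)CCCC.[Li+] | intermediate
12 | (3E,8S)-9-[(tert-butyldimethylsilyl)oxy]-4,8-dimethylnon-3-en-1-ol | CC(C)(C)[Si](C)(C)OC[C@@H](C)CCC/C(C)=C/CCO | intermediate
13 | (3E,8S)-9-[(tert-butyldimethylsilyl)oxy]-4,8-dimethylnon-3-enal | CC(C)(C)[Si](C)(C)OC[C@@H](C)CCC/C(C)=C/CC=O | intermediate
14 | isopropenylmagnesium bromide | CC(=C)[Mg]Br | starting material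
15 | (5E,10S)-11-[(tert-butyldimethylsilyl)oxy]-2,6,10-trimethylundeca-1,5-dien-3-ol, both C3 epimers | CC(C)(C)[Si](C)(C)OC[C@@H](C)CCC/C(C)=C/CC(O)C(C)=C | intermediate
16 | 3-acetylfuran | CC(=O)c1ccoc1 | starting material
17 | 3-(1,1-dimethoxyethyl)furan | COC(C)(OC)c1ccoc1 | intermediate
18 | tert-butyl{[(2S,6E)-9-[1-(furan-3-yl)-1-methoxyethoxy]-2,6,10-trimethylundeca-6,10-dien-1-yl]oxy}dimethylsilane, mixture at C9 and the ketal carbon | CC(C)(C)[Si](C)(C)OC[C@@H](C)CCC/C(C)=C/CC(OC(C)(OC)c1ccoc1)C(C)=C | intermediate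
19 | tert-butyl{[(2S,6E)-9-{[1-(furan-3-yl)ethenyl]oxy}-2,6,10-trimethylundeca-6,10-dien-1-yl]oxy}dimethylsilane, both C9 epimers | CC(C)(C)[Si](C)(C)OC[C@@H](C)CCC/C(C)=C/CC(OC(=C)c1ccoc1)C(C)=C | intermediate
20 | (4E,7E,12S)-13-[(tert-butyldimethylsilyl)oxy]-1-(furan-3-yl)-4,8,12-trimethyltrideca-4,7-dien-1-one | CC(C)(C)[Si](C)(C)OC[C@@H](C)CCC/C(C)=C/C/C=C(\C)CCC(=O)c1ccoc1 | intermediate
21 | (4E,7E,12S)-1-(furan-3-yl)-13-hydroxy-4,8,12-trimethyltrideca-4,7-dien-1-one | OC[C@@H](C)CCC/C(C)=C/C/C=C(\C)CCC(=O)c1ccoc1 | intermediate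
22 | (2S,6E,9E)-13-(furan-3-yl)-2,6,10-trimethyl-13-oxotrideca-6,9-dienal | O=C[C@@H](C)CCC/C(C)=C/C/C=C(\C)CCC(=O)c1ccoc1 | intermediate
23 | methyl 2-[bis(2,2,2-trifluoroethoxy)phosphoryl]acetate | COC(=O)CP(=O)(OCC(F)(F)F)OCC(F)(F)F | starting material
24 | methyl 2-[bis(2,2,2-trifluoroethoxy)phosphoryl]-2-diazoacetate | COC(=O)C(=[N+]=[N-])P(=O)(OCC(F)(F)F)OCC(F)(F)F | intermediate
25 | methyl 2-[bis(2,2,2-trifluoroethoxy)phosphoryl]-2-(propanoyloxy)acetate, racemic | CCC(=O)OC(C(=O)OC)P(=O)(OCC(F)(F)F)OCC(F)(F)F | intermediate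
26 | methyl (2E,4S,8E,11E)-15-(furan-3-yl)-4,8,12-trimethyl-15-oxo-2-(propanoyloxy)pentadeca-2,8,11-trienoate | CCC(=O)O/C(C(=O)OC)=C/[C@@H](C)CCC/C(C)=C/C/C=C(\C)CCC(=O)c1ccoc1 | intermediate
27 | (5E)-5-[(2S,6E,9E)-13-(furan-3-yl)-2,6,10-trimethyl-13-oxotrideca-6,9-dien-1-ylidene]-4-hydroxy-3-methylfuran-2(5H)-one | CC1=C(O)/C(=C\[C@@H](C)CCC/C(C)=C/C/C=C(\C)CCC(=O)c2ccoc2)OC1=O | target

**Step count**

Total: 16 steps. Longest linear sequence: 13 steps (steps 1–8, 10–12, 15, 16); step 9 and steps 13–14 are side branches.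

**Steps most likely to fail**

Step 15. Kinetic control may erode: reversible addition of the phosphonate anion, or acyl migration within the adduct, would leave the C4 chain trans to the ester or divert the adduct from olefination. The fallback sets out from 22 and returns at 27, replacing steps 15 and 16 by an aldol route with stereospecific dehydration. 3-Methyltetronic acid is etherified with allyl alcohol (TsOH, benzene, water removal) to 4-(allyloxy)-3-methylfuran-2(5H)-one F1. Its C5 anion (LiN(i-Pr)2, THF, −78 °C) adds to the aldehyde of 22 and should give 4-(allyloxy)-5-[(2S,6E,9E)-13-(furan-3-yl)-1-hydroxy-2,6,10-trimethyl-13-oxotrideca-6,9-dien-1-yl]-3-methylfuran-2(5H)-one F2 as a diastereomer mixture. The 5,1'-unlike pair (5S,1'R and 5R,1'S) is separated and dehydrated by syn elimination (Burgess reagent, benzene, 50 °C). This places the chain on the C4 side and should give (5E)-4-(allyloxy)-5-[(2S,6E,9E)-13-(furan-3-yl)-2,6,10-trimethyl-13-oxotrideca-6,9-dien-1-ylidene]-3-methylfuran-2(5H)-one F3. Neutral allyl transfer to morpholine (Pd(PPh3)4, THF, rt) then frees the tetronic acid 27.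

Step 16. The ketone enolate may take part in acyl transfer from the enol ester, and the excess amide base it demands may deprotonate C7 and scramble the C5=C6 geometry and the stereocentre. The fallback sets out from 21 and returns at 27, with the ketone masked so that no excess base is needed. Ketalisation of 21 (ethylene glycol, TsOH cat., benzene, water removal) gives (2S,6E,9E)-12-[2-(furan-3-yl)-1,3-dioxolan-2-yl]-2,6,10-trimethyldodeca-6,9-dien-1-ol F4. Buffered Dess–Martin oxidation gives (2S,6E,9E)-12-[2-(furan-3-yl)-1,3-dioxolan-2-yl]-2,6,10-trimethyldodeca-6,9-dienal F5. Olefination with 25 as in step 15 gives methyl (2E,4S,8E,11E)-14-[2-(furan-3-yl)-1,3-dioxolan-2-yl]-4,8,12-trimethyl-2-(propanoyloxy)tetradeca-2,8,11-trienoate F6. Dieckmann closure with only 2.2 equiv LiN(SiMe3)2 at −78 °C gives (5E)-5-{(2S,6E,9E)-12-[2-(furan-3-yl)-1,3-dioxolan-2-yl]-2,6,10-trimethyldodeca-6,9-dien-1-ylidene}-4-hydroxy-3-methylfuran-2(5H)-one F7. Hydrolysis of the dioxolane with aqueous acetic acid at rt gives 27.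

Step 10. Alcohol–ketal exchange and enol ether formation from the aryl ketal may be slow, and prolonged heating with acid could then ionise the allylic carbinol or cleave the silyl ether. The fallback sets out from 15 and returns at 20; it forms the same C16–C17 bond at the ester oxidation level and brings in the furan afterwards. Johnson orthoester Claisen rearrangement of 15 (MeC(OEt)3, EtCO2H cat., 140 °C) should give ethyl (4E,7E,12S)-13-[(tert-butyldimethylsilyl)oxy]-4,8,12-trimethyltrideca-4,7-dienoate F8. Aminolysis (MeNHOMe·HCl, i-PrMgCl, THF, −20 °C) gives (4E,7E,12S)-13-[(tert-butyldimethylsilyl)oxy]-N-methoxy-N,4,8,12-tetramethyltrideca-4,7-dienamide F9. Addition of furan-3-yllithium F10, made from 3-bromofuran and n-BuLi in THF at −78 °C, gives ketone 20.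

**Further compounds**

F1 | step 15 | 4-(allyloxy)-3-methylfuran-2(5H)-one | C=CCOC1=C(C)C(=O)OC1
F2 | step 15 | 4-(allyloxy)-5-[(2S,6E,9E)-13-(furan-3-yl)-1-hydroxy-2,6,10-trimethyl-13-oxotrideca-6,9-dien-1-yl]-3-methylfuran-2(5H)-one, mixture at C5 and C1' | C=CCOC1=C(C)C(=O)OC1C(O)[C@@H](C)CCC/C(C)=C/C/C=C(\C)CCC(=O)c2ccoc2
F3 | step 15 | (5E)-4-(allyloxy)-5-[(2S,6E,9E)-13-(furan-3-yl)-2,6,10-trimethyl-13-oxotrideca-6,9-dien-1-ylidene]-3-methylfuran-2(5H)-one | CC1=C(OCC=C)/C(=C\[C@@H](C)CCC/C(C)=C/C/C=C(\C)CCC(=O)c2ccoc2)OC1=O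
F4 | step 16 | (2S,6E,9E)-12-[2-(furan-3-yl)-1,3-dioxolan-2-yl]-2,6,10-trimethyldodeca-6,9-dien-1-ol | OC[C@@H](C)CCC/C(C)=C/C/C=C(\C)CCC1(OCCO1)c2ccoc2
F5 | step 16 | (2S,6E,9E)-12-[2-(furan-3-yl)-1,3-dioxolan-2-yl]-2,6,10-trimethyldodeca-6,9-dienal | O=C[C@@H](C)CCC/C(C)=C/C/C=C(\C)CCC1(OCCO1)c2ccoc2
F6 | step 16 | methyl (2E,4S,8E,11E)-14-[2-(furan-3-yl)-1,3-dioxolan-2-yl]-4,8,12-trimethyl-2-(propanoyloxy)tetradeca-2,8,11-trienoate | CCC(=O)O/C(C(=O)OC)=C/[C@@H](C)CCC/C(C)=C/C/C=C(\C)CCC1(OCCO1)c2ccoc2
F7 | step 16 | (5E)-5-{(2S,6E,9E)-12-[2-(furan-3-yl)-1,3-dioxolan-2-yl]-2,6,10-trimethyldodeca-6,9-dien-1-ylidene}-4-hydroxy-3-methylfuran-2(5H)-one | CC1=C(O)/C(=C\[C@@H](C)CCC/C(C)=C/C/C=C(\C)CCC2(OCCO2)c3ccoc3)OC1=O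
F8 | step 10 | ethyl (4E,7E,12S)-13-[(tert-butyldimethylsilyl)oxy]-4,8,12-trimethyltrideca-4,7-dienoate | CC(C)(C)[Si](C)(C)OC[C@@H](C)CCC/C(C)=C/C/C=C(\C)CCC(=O)OCC
F9 | step 10 | (4E,7E,12S)-13-[(tert-butyldimethylsilyl)oxy]-N-methoxy-N,4,8,12-tetramethyltrideca-4,7-dienamide | CC(C)(C)[Si](C)(C)OC[C@@H](C)CCC/C(C)=C/C/C=C(\C)CCC(=O)N(C)OC
F10 | step 10 | furan-3-yllithium | [Li]c1ccoc1
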